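The indane's five-membered ring is disconnected at C1–C7a and C2–C3. The key step exploits the fact that C3 is attached to C3a of the benzo ring and bears an aryl group: it can start as a diaryl ketone carbonyl that directs Cp*Rh(III) to the only unhindered ortho position, C7a–H. Ynone insertion then forms C7a–C1 and the C2 alkenyl–rhodium adds to that carbonyl to form C2–C3, closing the ring in one operation. The precursor is a benzyl-protected benzophenone whose C6 oxygen, para to C3a, carries a silyl group; once freed it gives a quinone methide for asymmetric reduction at C3, and a final hydrogenation sets C1 and C2 and removes all benzyl groups.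

Key step: step 6

Remarks
- Atom labels C1–C7a are those of the indane of the target throughout.
- The target SMILES encodes the (1R,2R,3R) isomer in which the C1 aroyl, C2 aryl and C3 aryl groups are all cis; the route is planned for this isomer.
- Permanent phenol protection is benzyl and the C6 oxygen carries TIPS. The last step is then a neutral hydrogenation/hydrogenolysis, and no Lewis-acidic dealkylation touches the all-cis C1 centre α to the ketone.
- Compounds 4, 8 and 9 are taken as catalogue compounds.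
- The sense of induction in step 8 cannot be predicted with confidence. A scouting run would show which enantiomer of TRIP is the one leading to (S)-14.

Step 1
Reactants: 1 2,4-dihydroxybenzaldehyde
Product: 2 2-hydroxy-4-(triisopropylsilyloxy)benzaldehyde
Conditions: TIPSCl (1.05 equiv), imidazole, CH2Cl2, 0 °C
Reagents that add atoms: triisopropylsilyl chloride, CC(C)[Si](Cl)(C(C)C)C(C)C
Why: Regioselective silyl ether formation; the 2-OH is hydrogen-bonded to the aldehyde and hindered by it, so the bulky silyl chloride should react only at the more acidic, exposed 4-OH.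

Step 2
Reactants: 2 2-hydroxy-4-(triisopropylsilyloxy)benzaldehyde
Product: 3 2-(benzyloxy)-4-(triisopropylsilyloxy)benzaldehyde
Conditions: BnOH, PPh3, DIAD, THF, 0 °C to rt
Reagents that add atoms: benzyl alcohol, OCc1ccccc1
Why: Mitsunobu etherification of the acidic salicylaldehyde-type phenol runs under neutral conditions, which avoids the carbonate bases that can shift or cleave an aryl silyl ether.

Step 3
Reactants: 4 1,3-bis(benzyloxy)-5-bromobenzene; 3 2-(benzyloxy)-4-(triisopropylsilyloxy)benzaldehyde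
Product: 6 racemic [2-(benzyloxy)-4-(triisopropylsilyloxy)phenyl][3,5-bis(benzyloxy)phenyl]methanol, via [3,5-bis(benzyloxy)phenyl]lithium 5 (not isolated)
Conditions: 4, n-BuLi, THF, −78 °C; then 3, −78 to 0 °C; H2O
Reagents that add atoms: none
Why: Bromine–lithium exchange gives aryllithium 5, which adds 1,2 to the aldehyde; the carbinol centre forms as a racemate and is removed in step 4.

Step 4
Reactants: 6 racemic [2-(benzyloxy)-4-(triisopropylsilyloxy)phenyl][3,5-bis(benzyloxy)phenyl]methanol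
Product: 7 [2-(benzyloxy)-4-(triisopropylsilyloxy)phenyl][3,5-bis(benzyloxy)phenyl]methanone
Conditions: Dess–Martin periodinane, CH2Cl2, 0 °C to rt
Reagents that add atoms: none
Why: Dess–Martin oxidation of a doubly benzylic secondary alcohol to the diaryl ketone; silyl and benzyl ethers are inert to the reagent.

Step 5
Reactants: 8 4-(benzyloxy)benzoyl chloride; 9 1-(benzyloxy)-4-ethynylbenzene
Product: 10 1,3-bis[4-(benzyloxy)phenyl]prop-2-yn-1-one
Conditions: PdCl2(PPh3)2 (2 mol%), CuI (4 mol%), Et3N (1.2 equiv), THF, rt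
Reagents that add atoms: none
Why: Acyl Sonogashira coupling of an aroyl chloride with a terminal arylacetylene under Pd/Cu catalysis should give the ynone directly at room temperature.

Step 6
Reactants: 7 [2-(benzyloxy)-4-(triisopropylsilyloxy)phenyl][3,5-bis(benzyloxy)phenyl]methanone; 10 1,3-bis[4-(benzyloxy)phenyl]prop-2-yn-1-one
Product: 11 racemic [7-(benzyloxy)-1-[3,5-bis(benzyloxy)phenyl]-2-[4-(benzyloxy)phenyl]-1-hydroxy-5-(triisopropylsilyloxy)-1H-inden-3-yl][4-(benzyloxy)phenyl]methanone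
Conditions: [Cp*RhCl2]2 (2.5 mol%), AgSbF6 (10 mol%), Cu(OAc)2 (30 mol%), DCE, 100 °C
Reagents that add atoms: none
Why: The ketone oxygen of 7 binds cationic Cp*Rh(III) and acetate-assisted concerted metalation–deprotonation at C7a–H gives a five-membered rhodacycle; 1,2-migratory insertion of ynone 10 into Rh–C7a forms C7a–C1, the C2 alkenyl–rhodium adds to the coordinated carbonyl to form C2–C3, and protonolysis of the rhodium alkoxide frees 11 without any change of oxidation state. The closest known reaction type is the Cp*Rh(III)-catalysed, ketone-directed C–H activation/carbocyclisation of aryl ketones with internal alkynes to 1H-inden-1-ols. The five-membered ring closes by a formal (3+2) annulation whose ring-forming event is a 5-exo-trig 1,2-addition of the alkenyl metal to C=O. The carbinol centre C3 is under no control and forms as a racemate, which is harmless because it is ionised in step 8. Site selectivity needs C7a–H to be the only accessible ortho C–H, which the substrate secures because C4 carries OBn and both ortho positions of the other ring are flanked by OBn groups that block the bulky Cp*Rh. Insertion must place the aryl-bearing alkyne carbon on rhodium, the usual orientation for aryl alkynes bearing a carbonyl group in Cp*Rh(III) annulations, here reinforced by the electron-rich 4-benzyloxyphenyl group.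

Step 7
Reactants: 11 racemic [7-(benzyloxy)-1-[3,5-bis(benzyloxy)phenyl]-2-[4-(benzyloxy)phenyl]-1-hydroxy-5-(triisopropylsilyloxy)-1H-inden-3-yl][4-(benzyloxy)phenyl]methanone
Product: 12 racemic [7-(benzyloxy)-1-[3,5-bis(benzyloxy)phenyl]-2-[4-(benzyloxy)phenyl]-1,5-dihydroxy-1H-inden-3-yl][4-(benzyloxy)phenyl]methanone
Conditions: TBAF, AcOH (1:1), THF, 0 °C
Reagents that add atoms: none
Why: Fluoride-mediated cleavage of the aryl silyl ether, buffered with acetic acid so that a free phenoxide cannot expel the tertiary hydroxyl prematurely; benzyl ethers and the enone are untouched.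

Step 8
Reactants: 12 racemic [7-(benzyloxy)-1-[3,5-bis(benzyloxy)phenyl]-2-[4-(benzyloxy)phenyl]-1,5-dihydroxy-1H-inden-3-yl][4-(benzyloxy)phenyl]methanone
Product: 14 [(1S)-7-(benzyloxy)-1-[3,5-bis(benzyloxy)phenyl]-2-[4-(benzyloxy)phenyl]-5-hydroxy-1H-inden-3-yl][4-(benzyloxy)phenyl]methanone, via 4-(benzyloxy)-1-[4-(benzyloxy)benzoyl]-3-[3,5-bis(benzyloxy)phenyl]-2-[4-(benzyloxy)phenyl]-6H-inden-6-one 13 (not isolated)
Conditions: TRIP (10 mol%, the enantiomer that furnishes (S)-14), Hantzsch ester (diethyl 2,6-dimethyl-1,4-dihydropyridine-3,5-dicarboxylate, 1.5 equiv), 4 Å MS, CH2Cl2, rt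
Reagents that add atoms: none
Why: Chiral phosphoric acid-catalysed transfer hydrogenation of an in situ para-quinone methide; the acid ionises the tertiary para-hydroxybenzylic alcohol to 13 (C3=C3a, C6=O) and, hydrogen-bonded to the C6 oxygen and to the N–H of the Hantzsch ester, steers hydride to one enantiotopic face of C3 in a 1,6-reduction that restores the arene, so C3 is set by the catalyst, while the other allylic terminus C1 carries the acyl group and is not attacked.

Step 9
Reactants: 14 [(1S)-7-(benzyloxy)-1-[3,5-bis(benzyloxy)phenyl]-2-[4-(benzyloxy)phenyl]-5-hydroxy-1H-inden-3-yl][4-(benzyloxy)phenyl]methanone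
Product: 16 [(1R,2R,3R)-3-(3,5-dihydroxyphenyl)-4,6-dihydroxy-2-(4-hydroxyphenyl)-2,3-dihydro-1H-inden-1-yl](4-hydroxyphenyl)methanone, via [(1S)-1-(3,5-dihydroxyphenyl)-5,7-dihydroxy-2-(4-hydroxyphenyl)-1H-inden-3-yl](4-hydroxyphenyl)methanone 15 (not isolated)
Conditions: H2 (5 bar), 10% Pd/C, EtOAc/MeOH, rt
Reagents that add atoms: none
Why: Heterogeneous catalytic hydrogenation; the five benzyl aryl ethers are hydrogenolysed and H2 adds syn to the tetrasubstituted C1=C2 enone bond from the face of C3–H, opposite the C3 aryl group, so C1–H and C2–H end up cis to C3–H (all-cis, 1R,2R,3R) under neutral conditions that leave the kinetic configuration at C1, α to the ketone, untouched.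

Compound list
1 | 2,4-dihydroxybenzaldehyde | O=Cc1ccc(O)cc1O | starting material
2 | 2-hydroxy-4-(triisopropylsilyloxy)benzaldehyde | O=Cc1ccc(O[Si](C(C)C)(C(C)C)C(C)C)cc1O | intermediate
3 | 2-(benzyloxy)-4-(triisopropylsilyloxy)benzaldehyde | O=Cc1ccc(O[Si](C(C)C)(C(C)C)C(C)C)cc1OCc1ccccc1 | intermediate
4 | 1,3-bis(benzyloxy)-5-bromobenzene | Brc1cc(OCc2ccccc2)cc(OCc2ccccc2)c1 | starting material
5 | [3,5-bis(benzyloxy)phenyl]lithium | [Li]c1cc(OCc2ccccc2)cc(OCc2ccccc2)c1 | intermediate
6 | racemic [2-(benzyloxy)-4-(triisopropylsilyloxy)phenyl][3,5-bis(benzyloxy)phenyl]methanol | OC(c1cc(OCc2ccccc2)cc(OCc2ccccc2)c1)c1ccc(O[Si](C(C)C)(C(C)C)C(C)C)cc1OCc1ccccc1 | intermediate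
7 | [2-(benzyloxy)-4-(triisopropylsilyloxy)phenyl][3,5-bis(benzyloxy)phenyl]methanone | O=C(c1cc(OCc2ccccc2)cc(OCc2ccccc2)c1)c1ccc(O[Si](C(C)C)(C(C)C)C(C)C)cc1OCc1ccccc1 | intermediate
8 | 4-(benzyloxy)benzoyl chloride | O=C(Cl)c1ccc(OCc2ccccc2)cc1 | starting material
9 | 1-(benzyloxy)-4-ethynylbenzene | C#Cc1ccc(OCc2ccccc2)cc1 | starting material
10 | 1,3-bis[4-(benzyloxy)phenyl]prop-2-yn-1-one | O=C(C#Cc1ccc(OCc2ccccc2)cc1)c1ccc(OCc2ccccc2)cc1 | intermediate
11 | racemic [7-(benzyloxy)-1-[3,5-bis(benzyloxy)phenyl]-2-[4-(benzyloxy)phenyl]-1-hydroxy-5-(triisopropylsilyloxy)-1H-inden-3-yl][4-(benzyloxy)phenyl]methanone | O=C(c1ccc(OCc2ccccc2)cc1)C1=C(c2ccc(OCc3ccccc3)cc2)C(O)(c2cc(OCc3ccccc3)cc(OCc3ccccc3)c2)c2c(OCc3ccccc3)cc(O[Si](C(C)C)(C(C)C)C(C)C)cc12 | intermediate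
12 | racemic [7-(benzyloxy)-1-[3,5-bis(benzyloxy)phenyl]-2-[4-(benzyloxy)phenyl]-1,5-dihydroxy-1H-inden-3-yl][4-(benzyloxy)phenyl]methanone | O=C(c1ccc(OCc2ccccc2)cc1)C1=C(c2ccc(OCc3ccccc3)cc2)C(O)(c2cc(OCc3ccccc3)cc(OCc3ccccc3)c2)c2c(OCc3ccccc3)cc(O)cc12 | intermediate
13 | 4-(benzyloxy)-1-[4-(benzyloxy)benzoyl]-3-[3,5-bis(benzyloxy)phenyl]-2-[4-(benzyloxy)phenyl]-6H-inden-6-one (para-quinone methide) | O=C1C=C(OCc2ccccc2)C2=C(c3cc(OCc4ccccc4)cc(OCc4ccccc4)c3)C(c3ccc(OCc4ccccc4)cc3)=C(C(=O)c3ccc(OCc4ccccc4)cc3)C2=C1 | intermediate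
14 | [(1S)-7-(benzyloxy)-1-[3,5-bis(benzyloxy)phenyl]-2-[4-(benzyloxy)phenyl]-5-hydroxy-1H-inden-3-yl][4-(benzyloxy)phenyl]methanone | O=C(c1ccc(OCc2ccccc2)cc1)C1=C(c2ccc(OCc3ccccc3)cc2)[C@H](c2cc(OCc3ccccc3)cc(OCc3ccccc3)c2)c2c(OCc3ccccc3)cc(O)cc12 | intermediate
15 | [(1S)-1-(3,5-dihydroxyphenyl)-5,7-dihydroxy-2-(4-hydroxyphenyl)-1H-inden-3-yl](4-hydroxyphenyl)methanone | O=C(c1ccc(O)cc1)C1=C(c2ccc(O)cc2)[C@H](c2cc(O)cc(O)c2)c2c(O)cc(O)cc12 | intermediate
16 | [(1R,2R,3R)-3-(3,5-dihydroxyphenyl)-4,6-dihydroxy-2-(4-hydroxyphenyl)-2,3-dihydro-1H-inden-1-yl](4-hydroxyphenyl)methanone | O=C(c1ccc(O)cc1)[C@H]1c2cc(O)cc(O)c2[C@@H](c2cc(O)cc(O)c2)[C@H]1c1ccc(O)cc1 | target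

Total step count: 9. Longest linear sequence: 8 steps (steps 1, 2, 3, 4, 6, 7, 8, 9); step 5 is a one-step side branch.

Steps most likely to fail

1. Step 6. The ynone may insert in the reversed orientation, with the acyl-bearing carbon on rhodium. The acyl-deactivated alkenyl–rhodium may also be protonated before it adds to the hindered, electron-rich diaryl ketone, giving hydroarylation without ring closure. Metalation may further be slowed because the ortho benzyloxy group twists the carbonyl out of the ring plane. Fallback, setting out from 10 and 7 and returning at 12: the conjugation is removed from the alkyne, so that it behaves as an aryl–alkyl alkyne with the established orientation and gives a more nucleophilic alkenyl–rhodium. Luche reduction of 10 (NaBH4, CeCl3·7H2O, MeOH/THF, 0 °C) should give racemic 1,3-bis[4-(benzyloxy)phenyl]prop-2-yn-1-ol F1. Silylation (TBSCl, imidazole, DMF) should give tert-butyl({1,3-bis[4-(benzyloxy)phenyl]prop-2-yn-1-yl}oxy)dimethylsilane F2. The same Cp*Rh(III) annulation of F2 with 7 should then give 7-(benzyloxy)-1-[3,5-bis(benzyloxy)phenyl]-2-[4-(benzyloxy)phenyl]-3-{[4-(benzyloxy)phenyl][(tert-butyldimethylsilyl)oxy]methyl}-5-(triisopropylsilyloxy)-1H-inden-1-ol F3 as a mixture of racemic diastereomers. TBAF (THF, 0 °C to rt) removes both silyl groups to give 7-(benzyloxy)-1-[3,5-bis(benzyloxy)phenyl]-2-[4-(benzyloxy)phenyl]-3-{[4-(benzyloxy)phenyl](hydroxy)methyl}-1H-indene-1,5-diol F4. MnO2 (CH2Cl2, rt) oxidises only the allylic, benzylic secondary alcohol and should deliver 12.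

2. Step 8. Enantiofacial discrimination at C3 may be poor because the acid binds at the remote C6 oxygen of a flat, cross-conjugated quinone methide. Hydride may be delivered to C2 instead of C3, the quinone methide may oligomerise if ionisation outpaces reduction, and the C3–H of the product may be eroded by vinylogous enolisation. Fallback, setting out from 12 and returning at 14: ionic hydrogenation without asymmetric induction (Et3SiH, TFA, CH2Cl2, −20 °C) should give racemic [7-(benzyloxy)-1-[3,5-bis(benzyloxy)phenyl]-2-[4-(benzyloxy)phenyl]-5-hydroxy-1H-inden-3-yl][4-(benzyloxy)phenyl]methanone F5. This is resolved by preparative chromatography on a chiral stationary phase (SFC, polysaccharide carbamate column) into 14 and its enantiomer [(1R)-7-(benzyloxy)-1-[3,5-bis(benzyloxy)phenyl]-2-[4-(benzyloxy)phenyl]-5-hydroxy-1H-inden-3-yl][4-(benzyloxy)phenyl]methanone F6, which is discarded.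

3. Step 9. On the palladium surface the C1=C2 bond may migrate to C2=C3 before saturation, which would scramble C3. The tetrasubstituted alkene may also be reduced incompletely, hydrogen may be delivered from the wrong face, or the aryl ketone may be over-reduced during the long exposure needed. Fallback, setting out from 14 and returning at 16: alkene saturation and deprotection are separated. Homogeneous hydrogenation with a cationic iridium catalyst ([Ir(cod)(PCy3)(py)]BArF, H2 50 bar, CH2Cl2, rt), which reduces tetrasubstituted alkenes and is less prone to double-bond migration than palladium on carbon, should give [(1R,2R,3R)-4-(benzyloxy)-3-[3,5-bis(benzyloxy)phenyl]-2-[4-(benzyloxy)phenyl]-6-hydroxy-2,3-dihydro-1H-inden-1-yl][4-(benzyloxy)phenyl]methanone F7. Short hydrogenolysis of the benzyl ethers (H2 1 bar, Pd/C, EtOAc/MeOH, rt) then gives 16.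

Further compounds
F1 | step 6 | racemic 1,3-bis[4-(benzyloxy)phenyl]prop-2-yn-1-ol | OC(C#Cc1ccc(OCc2ccccc2)cc1)c1ccc(OCc2ccccc2)cc1
F2 | step 6 | racemic tert-butyl({1,3-bis[4-(benzyloxy)phenyl]prop-2-yn-1-yl}oxy)dimethylsilane | CC(C)(C)[Si](C)(C)OC(C#Cc1ccc(OCc2ccccc2)cc1)c1ccc(OCc2ccccc2)cc1
F3 | step 6 | 7-(benzyloxy)-1-[3,5-bis(benzyloxy)phenyl]-2-[4-(benzyloxy)phenyl]-3-{[4-(benzyloxy)phenyl][(tert-butyldimethylsilyl)oxy]methyl}-5-(triisopropylsilyloxy)-1H-inden-1-ol (racemic diastereomers) | CC(C)(C)[Si](C)(C)OC(c1ccc(OCc2ccccc2)cc1)C1=C(c2ccc(OCc3ccccc3)cc2)C(O)(c2cc(OCc3ccccc3)cc(OCc3ccccc3)c2)c2c(OCc3ccccc3)cc(O[Si](C(C)C)(C(C)C)C(C)C)cc12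
F4 | step 6 | 7-(benzyloxy)-1-[3,5-bis(benzyloxy)phenyl]-2-[4-(benzyloxy)phenyl]-3-{[4-(benzyloxy)phenyl](hydroxy)methyl}-1H-indene-1,5-diol (racemic diastereomers) | OC(c1ccc(OCc2ccccc2)cc1)C1=C(c2ccc(OCc3ccccc3)cc2)C(O)(c2cc(OCc3ccccc3)cc(OCc3ccccc3)c2)c2c(OCc3ccccc3)cc(O)cc12
F5 | step 8 | racemic [7-(benzyloxy)-1-[3,5-bis(benzyloxy)phenyl]-2-[4-(benzyloxy)phenyl]-5-hydroxy-1H-inden-3-yl][4-(benzyloxy)phenyl]methanone | O=C(c1ccc(OCc2ccccc2)cc1)C1=C(c2ccc(OCc3ccccc3)cc2)C(c2cc(OCc3ccccc3)cc(OCc3ccccc3)c2)c2c(OCc3ccccc3)cc(O)cc12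
F6 | step 8 | [(1R)-7-(benzyloxy)-1-[3,5-bis(benzyloxy)phenyl]-2-[4-(benzyloxy)phenyl]-5-hydroxy-1H-inden-3-yl][4-(benzyloxy)phenyl]methanone | O=C(c1ccc(OCc2ccccc2)cc1)C1=C(c2ccc(OCc3ccccc3)cc2)[C@@H](c2cc(OCc3ccccc3)cc(OCc3ccccc3)c2)c2c(OCc3ccccc3)cc(O)cc12
F7 | step 9 | [(1R,2R,3R)-4-(benzyloxy)-3-[3,5-bis(benzyloxy)phenyl]-2-[4-(benzyloxy)phenyl]-6-hydroxy-2,3-dihydro-1H-inden-1-yl][4-(benzyloxy)phenyl]methanone | O=C(c1ccc(OCc2ccccc2)cc1)[C@H]1c2cc(O)cc(OCc3ccccc3)c2[C@@H](c2cc(OCc3ccccc3)cc(OCc3ccccc3)c2)[C@H]1c1ccc(OCc2ccccc2)cc1
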